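**Retrosynthetic overview**
- The target comes from its bis-benzyl ether (naphthol oxygen and side-chain oxygen) by one neutral hydrogenolysis at the end.
- Key disconnection: the aryl C–O bond between the naphthalene peri carbon and the hemiaminal oxygen. It is made by an enantioconvergent, hydroxyl-directed peri C–H etherification of a configurationally labile 3-aryl-3-hydroxyisoindolinone, which closes the furan ring and fixes the spiro centre.
- The hydroxylactam comes from a diaryl carbinol (oxidation, then ring–chain closure of the keto amide). The carbinol comes from ortho-lithiated N-[2-(benzyloxy)ethyl]-3-methoxybenzamide and 2-(benzyloxy)-6-methyl-1-naphthaldehyde.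
- Building blocks: 3-methoxybenzoyl chloride with 2-(benzyloxy)ethanamine, and 6-methylnaphthalen-2-ol (ortho-formylation, benzylation).
- Ring order: lactam ring (step 5), then the furan ring together with the spiro centre (step 6).

Assumptions: 6-methylnaphthalen-2-ol and 2-(benzyloxy)ethan-1-amine are bought as catalogue chemicals. Which ligand antipode gives the (R) product in step 6 cannot be predicted and must be found by experiment.

**Route**

Step 1
Reactants: 1 3-methoxybenzoyl chloride; 2 2-(benzyloxy)ethan-1-amine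
Product: 3 N-[2-(benzyloxy)ethyl]-3-methoxybenzamide
Conditions: 2 M aq NaOH, CH2Cl2, 0 °C to rt
Reagents that add atoms: none
Why: Schotten–Baumann acylation of a primary amine by an aroyl chloride is fast and clean; no stereocentre is formed.

Step 2
Reactants: 4 6-methylnaphthalen-2-ol
Product: 6 2-hydroxy-6-methyl-1-naphthaldehyde, via 1-(hydroxymethyl)-6-methylnaphthalen-2-ol 5 (not isolated)
Conditions: MgCl2 (1.5 equiv), Et3N (3.75 equiv), (CH2O)n (excess), MeCN, reflux; dilute HCl work-up
Reagents that add atoms: paraformaldehyde (reacts as formaldehyde), C=O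
Why: Casnati–Skattebøl ortho-formylation: the magnesium naphtholate delivers formaldehyde to C1 (the most nucleophilic site of a 2-naphthol), and the benzylic alkoxide 5 is oxidised by a second formaldehyde through an Oppenauer-type hydride transfer; no stereocentre.

Step 3
Reactants: 6 2-hydroxy-6-methyl-1-naphthaldehyde
Product: 7 2-(benzyloxy)-6-methyl-1-naphthaldehyde
Conditions: BnBr (1.2 equiv), K2CO3 (2 equiv), DMF, 50 °C
Reagents that add atoms: benzyl bromide, BrCc1ccccc1
Why: Williamson ether synthesis on the acidic naphthol; the benzyl group shields the naphthol from the oxidant of step 6 and blocks ortho-quinone-methide chemistry until the end.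

Step 4
Reactants: 3 N-[2-(benzyloxy)ethyl]-3-methoxybenzamide; 7 2-(benzyloxy)-6-methyl-1-naphthaldehyde
Product: 9 N-[2-(benzyloxy)ethyl]-2-{[2-(benzyloxy)-6-methylnaphthalen-1-yl](hydroxy)methyl}-3-methoxybenzamide (racemic), via ortho-lithiated lithium amidate 8 (not isolated)
Conditions: 3 (1.2 equiv), n-BuLi (2.5 equiv), TMEDA, THF, −78 to −30 °C; then 7, −78 to −20 °C; H2O quench
Reagents that add atoms: none
Why: Directed ortho-metalation: the N-lithio amidate and the methoxy group jointly direct the second lithiation to the shared C2 position, and aryllithium 8 adds to the non-enolisable aldehyde; the carbinol centre forms racemic and is erased in step 5.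

Step 5
Reactants: 9 N-[2-(benzyloxy)ethyl]-2-{[2-(benzyloxy)-6-methylnaphthalen-1-yl](hydroxy)methyl}-3-methoxybenzamide
Product: 11 2-[2-(benzyloxy)ethyl]-3-[2-(benzyloxy)-6-methylnaphthalen-1-yl]-3-hydroxy-4-methoxyisoindolin-1-one (racemic), via open keto amide 10 (not isolated)
Conditions: IBX (1.5 equiv), DMSO, rt
Reagents that add atoms: none
Why: IBX oxidation of the diaryl carbinol gives keto amide 10, which closes by ring–chain tautomerism (amide N–H adds to the ketone) to hydroxylactam 11; its hemiaminal centre is racemic and labile, which step 6 exploits.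

Step 6
Reactants: 11 2-[2-(benzyloxy)ethyl]-3-[2-(benzyloxy)-6-methylnaphthalen-1-yl]-3-hydroxy-4-methoxyisoindolin-1-one
Product: 12 (R)-3'-(benzyloxy)-2-[2-(benzyloxy)ethyl]-7-methoxy-7'-methyl-2'H-spiro[isoindoline-1,2'-naphtho[1,8-bc]furan]-3-one
Conditions: Pd(OAc)2 (10 mol %), Boc-tert-leucine (20 mol %; the antipode that gives the (R) spiro centre), PhI(OAc)2 (1.5 equiv), Li2CO3 (1.5 equiv), C6F6, 80 °C
Reagents that add atoms: none
Why: Proposed new method: a hemiaminal-hydroxyl-directed, enantioconvergent peri C–H etherification. The alkoxide of 11 binds divalent palladium carrying the chiral amino-acid carboxylate; concerted metalation–deprotonation at the naphthalene peri C8–H (the only C–H in reach, since both positions ortho to the carbinol carbon carry OMe or OBn) gives a six-membered palladacycle; PhI(OAc)2 oxidises it to tetravalent palladium, and C–O reductive elimination closes the furan ring. Because 11 racemises under the basic, warm conditions through keto amide 10, the chiral ligand can funnel all material through the faster-metalating hemiaminal enantiomer (dynamic kinetic resolution), which sets the spiro centre as (R). Closest known chemistry: Pd(OAc)2/PhI(OAc)2 hydroxyl-directed C–H activation/C–O cyclisation of tertiary alcohols to dihydrobenzofurans, and amino-acid-ligand-controlled enantioselective C–H activation/C–O lactonisation to benzofuranones; neither has been shown for a peri C–H bond, a hemiaminal hydroxyl or a dynamic kinetic resolution.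

Step 7
Reactants: 12 (R)-3'-(benzyloxy)-2-[2-(benzyloxy)ethyl]-7-methoxy-7'-methyl-2'H-spiro[isoindoline-1,2'-naphtho[1,8-bc]furan]-3-one
Product: 14 (R)-3'-hydroxy-2-(2-hydroxyethyl)-7-methoxy-7'-methyl-2'H-spiro[isoindoline-1,2'-naphtho[1,8-bc]furan]-3-one (target), via side-chain mono-benzyl ether 13 (not isolated)
Conditions: H2 (1 atm), Pd/C (10 wt % Pd), EtOAc/EtOH, rt, stopped at full conversion
Reagents that add atoms: none
Why: Heterogeneous hydrogenolysis cleaves the two primary benzyl C–O bonds (the aryl benzyl ether first, giving 13), while the quaternary, shielded spiro C–O bond should be too hindered to reach the catalyst surface; the neutral medium avoids ionisation of the N,O-ketal and ortho-quinone-methide ring opening, so the (R) centre from step 6 is kept.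

**Compound list**

1 | 3-methoxybenzoyl chloride | COc1cccc(C(=O)Cl)c1 | starting material
2 | 2-(benzyloxy)ethan-1-amine | NCCOCc1ccccc1 | starting material
3 | N-[2-(benzyloxy)ethyl]-3-methoxybenzamide | COc1cccc(C(=O)NCCOCc2ccccc2)c1 | intermediate
4 | 6-methylnaphthalen-2-ol | Cc1ccc2cc(O)ccc2c1 | starting material
5 | 1-(hydroxymethyl)-6-methylnaphthalen-2-ol (present as its magnesium salt, not isolated) | Cc1ccc2c(CO)c(O)ccc2c1 | intermediate
6 | 2-hydroxy-6-methyl-1-naphthaldehyde | Cc1ccc2c(C=O)c(O)ccc2c1 | intermediate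
7 | 2-(benzyloxy)-6-methyl-1-naphthaldehyde | Cc1ccc2c(C=O)c(OCc3ccccc3)ccc2c1 | intermediate
8 | lithium N-[2-(benzyloxy)ethyl]-2-lithio-3-methoxybenzamidate (not isolated) | COc1cccc(C(=O)N([Li])CCOCc2ccccc2)c1[Li] | intermediate
9 | N-[2-(benzyloxy)ethyl]-2-{[2-(benzyloxy)-6-methylnaphthalen-1-yl](hydroxy)methyl}-3-methoxybenzamide (racemic) | COc1cccc(C(=O)NCCOCc2ccccc2)c1C(O)c1c(OCc2ccccc2)ccc2cc(C)ccc12 | intermediate
10 | N-[2-(benzyloxy)ethyl]-2-[2-(benzyloxy)-6-methyl-1-naphthoyl]-3-methoxybenzamide (open keto amide, not isolated) | COc1cccc(C(=O)NCCOCc2ccccc2)c1C(=O)c1c(OCc2ccccc2)ccc2cc(C)ccc12 | intermediate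
11 | 2-[2-(benzyloxy)ethyl]-3-[2-(benzyloxy)-6-methylnaphthalen-1-yl]-3-hydroxy-4-methoxyisoindolin-1-one (racemic, labile) | COc1cccc2c1C(O)(c1c(OCc3ccccc3)ccc3cc(C)ccc13)N(CCOCc1ccccc1)C2=O | intermediate
12 | (R)-3'-(benzyloxy)-2-[2-(benzyloxy)ethyl]-7-methoxy-7'-methyl-2'H-spiro[isoindoline-1,2'-naphtho[1,8-bc]furan]-3-one | COc1cccc2c1[C@@]1(Oc3cc(C)cc4ccc(OCc5ccccc5)c1c34)N(CCOCc1ccccc1)C2=O | intermediate
13 | (R)-2-[2-(benzyloxy)ethyl]-3'-hydroxy-7-methoxy-7'-methyl-2'H-spiro[isoindoline-1,2'-naphtho[1,8-bc]furan]-3-one (not isolated) | COc1cccc2c1[C@@]1(Oc3cc(C)cc4ccc(O)c1c34)N(CCOCc1ccccc1)C2=O | intermediate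
14 | (R)-3'-hydroxy-2-(2-hydroxyethyl)-7-methoxy-7'-methyl-2'H-spiro[isoindoline-1,2'-naphtho[1,8-bc]furan]-3-one | COc1cccc2c1[C@@]1(Oc3cc(C)cc4ccc(O)c1c34)N(CCO)C2=O | target

**Summary**

Total steps: 7. Longest linear sequence: 6 (steps 2 to 7 from 4; step 1 is a one-step side branch).

The three steps most likely to fail:

Step 6 (the new step). Risks:
- The crowded hemiaminal alkoxide may bind palladium poorly.
- The palladium alkoxide may lose an aryl group by β-carbon elimination.
- Peri acetoxylation may compete with ring closure.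
- Racemisation of 11 may be too slow, or the ligand may discriminate poorly, giving low ee.

Fallback with known chemistry, setting out from aldehyde 7 and returning at 12: aldehyde-directed peri C–H bromination (Pd(OAc)2 cat., N-bromosuccinimide, 1,2-dichloroethane, 80 °C; C2 and C6 are blocked) gives 2-(benzyloxy)-8-bromo-6-methyl-1-naphthaldehyde F1. Addition of lithiated amide 8 as in step 4 gives the bromo carbinol N-[2-(benzyloxy)ethyl]-2-{[2-(benzyloxy)-8-bromo-6-methylnaphthalen-1-yl](hydroxy)methyl}-3-methoxybenzamide F2. IBX oxidation gives the bromo keto amide F3, which closes to the bromo hydroxylactam F4. Ullmann-type intramolecular O-arylation (CuI 10 mol %, 1,10-phenanthroline, Cs2CO3, toluene, 110 °C) closes the furan ring to the racemic dibenzyl ether F5. Preparative chiral SFC then gives (R)-12, and step 7 follows unchanged.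

Step 4. Risks: addition of the doubly ortho-substituted aryllithium 8 to the hindered aldehyde 7 may be slow, and carbinol 9 may lactonise to a phthalide with loss of the amine.

Fallback, setting out from 3 and 4 and returning at 11 (compounds 5, 6, 7, 9 and 10 are then not needed): lithiated amide 8 is quenched with DMF to give 2-[2-(benzyloxy)ethyl]-3-hydroxy-4-methoxyisoindolin-1-one F6. TsOH-catalysed N-acyliminium Friedel–Crafts amidoalkylation of naphthol 4 (CH2Cl2, rt; 2-naphthols react at C1) gives 2-[2-(benzyloxy)ethyl]-3-(2-hydroxy-6-methylnaphthalen-1-yl)-4-methoxyisoindolin-1-one F7. Benzylation (BnBr, K2CO3, DMF) gives the benzyl ether F8. Base-mediated aerobic C3–H hydroxylation (Cs2CO3 cat., P(OEt)3, O2, DMSO, rt) runs through the C3 hydroperoxide F9 and gives hydroxylactam 11.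

Step 7. Risks: hydrogenolysis of the doubly benzylic spiro C–O bond, or loss of ee once the free naphthol is present.

Fallback, setting out from 12 and returning at 14: replace the reduction by a Lewis-acid dealkylation (BCl3, pentamethylbenzene as benzyl-cation scavenger, CH2Cl2, −78 to −30 °C, then MeOH quench). No hydrogen or metal surface is involved, so the ketal C–O bond cannot be hydrogenolysed. The lactam carbonyl binds BCl3 first, which disfavours ionisation of the N,O-ketal. No new compound is made; ee is rechecked by chiral HPLC.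

Further compounds
F1 | step 6 | 2-(benzyloxy)-8-bromo-6-methyl-1-naphthaldehyde | Cc1cc(Br)c2c(C=O)c(OCc3ccccc3)ccc2c1
F2 | step 6 | N-[2-(benzyloxy)ethyl]-2-{[2-(benzyloxy)-8-bromo-6-methylnaphthalen-1-yl](hydroxy)methyl}-3-methoxybenzamide (racemic) | COc1cccc(C(=O)NCCOCc2ccccc2)c1C(O)c1c(OCc2ccccc2)ccc2cc(C)cc(Br)c12
F3 | step 6 | N-[2-(benzyloxy)ethyl]-2-[2-(benzyloxy)-8-bromo-6-methyl-1-naphthoyl]-3-methoxybenzamide | COc1cccc(C(=O)NCCOCc2ccccc2)c1C(=O)c1c(OCc2ccccc2)ccc2cc(C)cc(Br)c12
F4 | step 6 | 2-[2-(benzyloxy)ethyl]-3-[2-(benzyloxy)-8-bromo-6-methylnaphthalen-1-yl]-3-hydroxy-4-methoxyisoindolin-1-one (racemic) | COc1cccc2c1C(O)(c1c(OCc3ccccc3)ccc3cc(C)cc(Br)c13)N(CCOCc1ccccc1)C2=O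
F5 | step 6 | racemic 3'-(benzyloxy)-2-[2-(benzyloxy)ethyl]-7-methoxy-7'-methyl-2'H-spiro[isoindoline-1,2'-naphtho[1,8-bc]furan]-3-one | COc1cccc2c1C1(Oc3cc(C)cc4ccc(OCc5ccccc5)c1c34)N(CCOCc1ccccc1)C2=O
F6 | step 4 | 2-[2-(benzyloxy)ethyl]-3-hydroxy-4-methoxyisoindolin-1-one (racemic) | COc1cccc2c1C(O)N(CCOCc1ccccc1)C2=O
F7 | step 4 | 2-[2-(benzyloxy)ethyl]-3-(2-hydroxy-6-methylnaphthalen-1-yl)-4-methoxyisoindolin-1-one (racemic) | COc1cccc2c1C(c1c(O)ccc3cc(C)ccc13)N(CCOCc1ccccc1)C2=O
F8 | step 4 | 2-[2-(benzyloxy)ethyl]-3-[2-(benzyloxy)-6-methylnaphthalen-1-yl]-4-methoxyisoindolin-1-one (racemic) | COc1cccc2c1C(c1c(OCc3ccccc3)ccc3cc(C)ccc13)N(CCOCc1ccccc1)C2=O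
F9 | step 4 | 2-[2-(benzyloxy)ethyl]-3-[2-(benzyloxy)-6-methylnaphthalen-1-yl]-3-hydroperoxy-4-methoxyisoindolin-1-one (racemic) | COc1cccc2c1C(OO)(c1c(OCc3ccccc3)ccc3cc(C)ccc13)N(CCOCc1ccccc1)C2=O
F0 | step 7 | none | none
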